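**Strategy**

Ring A carries four adjacent oxygenated carbons (C6, C7, C8, C8a) flanked by C5–H and C4a, which maps onto the four carbons of dimethyl squarate plus a two-carbon alkenyl unit. The route therefore disconnects the C4a–C8a bond. Heating a 4-alkenyl-2,3,4-trimethoxycyclobutenone opens the four-membered ring to a dienylketene that electrocyclises and aromatises. This delivers ring A in one operation with three methyl ethers in place, O1 as the only free hydroxyl and C4 attached as a masked acetyl group. The precursor is the O-methylated adduct of an (E)-β-lithiovinyl ketone ketal and dimethyl squarate. Ring C is then closed by chalcone formation and Algar–Flynn–Oyamada oxidation, followed by one methylation.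

Key step: step 4

Remark: the target is achiral. Compounds 7, 8, 10 and 15 carry transient stereocentres and should form as racemates; 7, 8 and 10 are drawn without configuration, 15 with its relative (trans) configuration.

**Route**

Step 1
Reactants: 1 but-3-yn-2-one
Product: 2 (3E)-4-bromobut-3-en-2-one
Conditions: HBr (33 % in AcOH, 1.1 equiv), CH2Cl2, 0 °C to rt
Reagents that add atoms: hydrogen bromide, Br
Why: Conjugate hydrobromination of the ynone; bromide adds reversibly to the β-bromo enone under HBr, so the mixture should settle on the more stable E isomer.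

Step 2
Reactants: 2 (3E)-4-bromobut-3-en-2-one; 3 ethylene glycol
Product: 4 2-[(E)-2-bromoethenyl]-2-methyl-1,3-dioxolane
Conditions: TsOH·H2O (cat.), benzene, reflux, Dean–Stark
Reagents that add atoms: none
Why: Acid-catalysed ketalisation driven by azeotropic water removal, as used to turn β-bromo enones into β-acylvinyl anion equivalents; the alkene geometry is fixed once the carbonyl is masked.

Step 3
Reactants: 4 2-[(E)-2-bromoethenyl]-2-methyl-1,3-dioxolane; 5 dimethyl squarate (3,4-dimethoxycyclobut-3-ene-1,2-dione)
Product: 8 rac-2,3,4-trimethoxy-4-[(E)-2-(2-methyl-1,3-dioxolan-2-yl)ethenyl]cyclobut-2-en-1-one, via alkenyllithium 6 (not isolated), via lithium alkoxide 7 (not isolated)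
Conditions: t-BuLi (2.0 equiv), THF, −78 °C; cannulated into 5, THF, −78 °C; then MeOTf (1.5 equiv), −78 °C to 0 °C
Reagents that add atoms: methyl trifluoromethanesulfonate, COS(=O)(=O)C(F)(F)F
Why: Bromine–lithium exchange retains the E geometry, the alkenyllithium adds 1,2 to one of the two equivalent squarate carbonyls, and the tertiary lithium alkoxide is O-methylated in the same flask (organolithium addition to a squarate ester with alkoxide capture); the new quaternary stereocentre forms as a racemate and is erased in step 4.

Step 4
Reactants: 8 rac-2,3,4-trimethoxy-4-[(E)-2-(2-methyl-1,3-dioxolan-2-yl)ethenyl]cyclobut-2-en-1-one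
Product: 11 2,3,4-trimethoxy-6-(2-methyl-1,3-dioxolan-2-yl)phenol, via dienylketene 9 (not isolated), via cyclohexadienone 10 (not isolated)
Conditions: toluene (0.02 M, degassed), 110 °C, Ar
Reagents that add atoms: none
Why: Heating should trigger conrotatory 4π opening of the bond between the carbonyl carbon and the quaternary carbon to give dienylketene 9, which closes between the ketene carbon (future C8a) and the alkene terminus (future C4a) to dienone 10 and then tautomerises to phenol 11. The closest known reaction type is the Moore rearrangement of squarate-derived 4-alkenylcyclobutenones to oxygenated phenols. Ring A is closed by a thermal disrotatory 6π electrocyclisation that forms the single new C–C bond of the six-membered carbocycle. No stereocentre survives: the quaternary centre of 8 is lost on ring opening and the sp3 centre of 10 on enolisation. The step needs torquoselectivity, with the alkenyl group rotating inward; the 4-methoxy group, as a donor, should rotate outward and so place the alkenyl group cis to the ketene. The same methyl ether ensures that only the former carbonyl oxygen emerges as a free hydroxyl, so the four oxygens of ring A are differentiated without protecting-group steps.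

Step 5
Reactants: 11 2,3,4-trimethoxy-6-(2-methyl-1,3-dioxolan-2-yl)phenol
Product: 12 1-(2-hydroxy-3,4,5-trimethoxyphenyl)ethan-1-one
Conditions: 1 M aq. HCl, THF, rt
Reagents that add atoms: water, O
Why: Acid-catalysed ketal hydrolysis; the aryl methyl ethers and the phenol are inert to dilute aqueous acid at room temperature.

Step 6
Reactants: 12 1-(2-hydroxy-3,4,5-trimethoxyphenyl)ethan-1-one; 13 4-methoxybenzaldehyde
Product: 16 3-hydroxy-6,7,8-trimethoxy-2-(4-methoxyphenyl)-4H-chromen-4-one, via chalcone 14 (not isolated), via dihydroflavonol 15 (not isolated)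
Conditions: KOH (50 % aq.), EtOH, rt; then EtOH, 30 % aq. H2O2, 0 °C to rt; HCl work-up
Reagents that add atoms: hydrogen peroxide, OO
Why: Claisen–Schmidt condensation should give the E-chalcone, and alkaline peroxide (Algar–Flynn–Oyamada reaction) should cyclise it through the 2'-phenoxide to the dihydroflavonol and oxidise that to the flavonol; the absence of a 6'-substituent disfavours the aurone pathway, and the two transient stereocentres of 15 are removed on oxidation.

Step 7
Reactants: 16 3-hydroxy-6,7,8-trimethoxy-2-(4-methoxyphenyl)-4H-chromen-4-one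
Product: 17 auranetin (3,6,7,8-tetramethoxy-2-(4-methoxyphenyl)-4H-chromen-4-one)
Conditions: MeI, K2CO3, acetone, reflux
Reagents that add atoms: iodomethane, CI
Why: Williamson-type O-methylation of the acidic 3-hydroxyl, the only free OH in 16.

**Compound list**

1 | but-3-yn-2-one | CC(=O)C#C | starting material
2 | (3E)-4-bromobut-3-en-2-one | CC(=O)/C=C/Br | intermediate
3 | ethylene glycol (ethane-1,2-diol) | OCCO | starting material
4 | 2-[(E)-2-bromoethenyl]-2-methyl-1,3-dioxolane | CC1(/C=C/Br)OCCO1 | intermediate
5 | dimethyl squarate (3,4-dimethoxycyclobut-3-ene-1,2-dione) | COC1=C(OC)C(=O)C1=O | starting material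
6 | [(E)-2-(2-methyl-1,3-dioxolan-2-yl)ethenyl]lithium | [Li]/C=C/C1(C)OCCO1 | intermediate (not isolated)
7 | lithium rac-2,3-dimethoxy-1-[(E)-2-(2-methyl-1,3-dioxolan-2-yl)ethenyl]-4-oxocyclobut-2-en-1-olate | [Li+].[O-]C1(/C=C/C2(C)OCCO2)C(OC)=C(OC)C1=O | intermediate (not isolated)
8 | rac-2,3,4-trimethoxy-4-[(E)-2-(2-methyl-1,3-dioxolan-2-yl)ethenyl]cyclobut-2-en-1-one | COC1=C(OC)C(OC)(/C=C/C2(C)OCCO2)C1=O | intermediate
9 | (3Z,5E)-2,3,4-trimethoxy-6-(2-methyl-1,3-dioxolan-2-yl)hexa-1,3,5-trien-1-one | COC(=C=O)/C(OC)=C(OC)\C=C\C1(C)OCCO1 | intermediate (not isolated)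
10 | rac-2,3,4-trimethoxy-6-(2-methyl-1,3-dioxolan-2-yl)cyclohexa-2,4-dien-1-one | COC1=CC(C2(C)OCCO2)C(=O)C(OC)=C1OC | intermediate (not isolated)
11 | 2,3,4-trimethoxy-6-(2-methyl-1,3-dioxolan-2-yl)phenol | COc1cc(C2(C)OCCO2)c(O)c(OC)c1OC | intermediate
12 | 1-(2-hydroxy-3,4,5-trimethoxyphenyl)ethan-1-one | CC(=O)c1cc(OC)c(OC)c(OC)c1O | intermediate
13 | 4-methoxybenzaldehyde | COc1ccc(C=O)cc1 | starting material
14 | (2E)-1-(2-hydroxy-3,4,5-trimethoxyphenyl)-3-(4-methoxyphenyl)prop-2-en-1-one | COc1ccc(/C=C/C(=O)c2cc(OC)c(OC)c(OC)c2O)cc1 | intermediate (not isolated)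
15 | rac-(2R,3R)-3-hydroxy-6,7,8-trimethoxy-2-(4-methoxyphenyl)-2,3-dihydro-4H-chromen-4-one (trans; one enantiomer drawn) | O=C1c2cc(OC)c(OC)c(OC)c2O[C@H](c2ccc(OC)cc2)[C@H]1O | intermediate (not isolated)
16 | 3-hydroxy-6,7,8-trimethoxy-2-(4-methoxyphenyl)-4H-chromen-4-one | COc1ccc(-c2oc3c(OC)c(OC)c(OC)cc3c(=O)c2O)cc1 | intermediate
17 | auranetin, 3,6,7,8-tetramethoxy-2-(4-methoxyphenyl)-4H-chromen-4-one | COc1ccc(-c2oc3c(OC)c(OC)c(OC)cc3c(=O)c2OC)cc1 | target

**Step count**

Total: 7 steps. Longest linear sequence: 7 steps, from but-3-yn-2-one 1; dimethyl squarate 5 and 4-methoxybenzaldehyde 13 enter as purchased.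

**Steps most likely to fail**

Step 4. The alkene terminus carries a quaternary ketal carbon, which may slow the 6π closure enough for the ketene to be lost to dimerisation or stray nucleophiles; the allylic ketal may also not survive prolonged heating. The fallback runs the same ring expansion on the unsubstituted vinyl analogue and attaches the acetyl group afterwards. It sets out from dimethyl squarate 5 and comes back at 12.
- CH2=CHMgBr (THF, −78 °C, aqueous quench) should give rac-4-ethenyl-4-hydroxy-2,3-dimethoxycyclobut-2-en-1-one F1.
- MeI, Ag2O and K2CO3 in MeCN should convert it into rac-4-ethenyl-2,3,4-trimethoxycyclobut-2-en-1-one F2.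
- Refluxing toluene should turn this into 2,3,4-trimethoxyphenol F3.
- Ac2O and pyridine should give 2,3,4-trimethoxyphenyl acetate F4.
- Fries rearrangement with BF3·OEt2 (neat, 90 °C) should move the acetyl group to the only free ortho position, since the para position is blocked, giving 12.

Step 3. The hindered tertiary lithium alkoxide may be captured incompletely because MeOTf is consumed by the solvent, or the alkoxide may fragment on warming. The fallback separates addition and etherification and methylates the neutral carbinol. It sets out from lithium alkoxide 7 and comes back at 8.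
- Quenching 7 cold with water should give rac-4-hydroxy-2,3-dimethoxy-4-[(E)-2-(2-methyl-1,3-dioxolan-2-yl)ethenyl]cyclobut-2-en-1-one F5, which is isolated.
- Silver-assisted etherification (MeI, Ag2O, K2CO3, MeCN, rt) should then give 8.

Step 2. The β-bromo enone is a vinylogous acyl bromide, so the diol may attack the β-carbon and displace bromide instead of ketalising the carbonyl, and the alkene geometry may erode under acid. The fallback masks the ketone before the vinyl metal is created and sets the E geometry by hydrometalation. It sets out from but-3-yn-2-one 1 and comes back at alkenyllithium 6.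
- 1,2-Bis(trimethylsilyloxy)ethane with catalytic TMSOTf (CH2Cl2, −78 °C) should give 2-ethynyl-2-methyl-1,3-dioxolane F6.
- Radical hydrostannation (Bu3SnH, cat. AIBN, 80 °C) should give tributyl[(E)-2-(2-methyl-1,3-dioxolan-2-yl)ethenyl]stannane F7.
- Tin–lithium exchange with n-BuLi (THF, −78 °C) should deliver 6, which is added to 5 as in step 3.

**Further compounds**

F1 | step 4 | rac-4-ethenyl-4-hydroxy-2,3-dimethoxycyclobut-2-en-1-one | COC1=C(OC)C(O)(C=C)C1=O
F2 | step 4 | rac-4-ethenyl-2,3,4-trimethoxycyclobut-2-en-1-one | COC1=C(OC)C(OC)(C=C)C1=O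
F3 | step 4 | 2,3,4-trimethoxyphenol | COc1ccc(O)c(OC)c1OC
F4 | step 4 | 2,3,4-trimethoxyphenyl acetate | COc1ccc(OC(C)=O)c(OC)c1OC
F5 | step 3 | rac-4-hydroxy-2,3-dimethoxy-4-[(E)-2-(2-methyl-1,3-dioxolan-2-yl)ethenyl]cyclobut-2-en-1-one | COC1=C(OC)C(O)(/C=C/C2(C)OCCO2)C1=O
F6 | step 2 | 2-ethynyl-2-methyl-1,3-dioxolane | CC1(C#C)OCCO1
F7 | step 2 | tributyl[(E)-2-(2-methyl-1,3-dioxolan-2-yl)ethenyl]stannane | CCCC[Sn](CCCC)(CCCC)/C=C/C1(C)OCCO1
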